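**Retrosynthetic overview**
1. The sulfate is put on last, at the C2 CH2OH; until then the C3 CH2OH and both phenols are benzyl ethers (one final hydrogenolysis) and the C2 CH2O is a TIPS ether.
2. Key disconnection: the bond from C1 to the pendant guaiacyl ring and the C2–C3 ring bond are cut together, giving an (E)-cinnamyl silyl ether with an ortho CH2–oxirane arm (one stereocentre, C3) and an aryl(trimethyl)silane.
3. Enabling feature: C1 is benzylic, para to the C6 OMe of the fused ring, and is the alkene partner of C2, which is bonded to C3. Attack of C2 on a C3 electrophile therefore leaves a stabilised cation at C1, exactly where the pendant ring (nucleophilic para to its oxygen) must be attached.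
4. Stereochemistry: C3 is bought as (R)-epichlorohydrin; C2 and C1 are relayed from it inside the key step (2,3-trans, then 1,2-trans).
5. Rings: benzo ring C4a–C8a bought; oxirane (temporary) made in step 4; carbocycle C1–C4 closed in step 6 as the oxirane opens; no ring formed afterwards.

Key step: step 6

Remark (numbering): locants C1–C8a are those of the tetralin core of the target (C1 pendant aryl, C2 sulfated CH2O, C3 CH2OH, C6 OMe, C7 OH).
Remark (sulfate): the sulfate monoester (17, 18) is drawn as the free hydrogen sulfate, the form given for the target; it would be handled as its sodium salt and the acid released by brief contact with an H+ ion-exchange resin.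

**Step 1**
Reactants: 1 5-(benzyloxy)-2-bromo-4-methoxybenzaldehyde
Product: 2 ethyl (E)-3-[5-(benzyloxy)-2-bromo-4-methoxyphenyl]prop-2-enoate
Conditions: (EtO)2P(O)CH2CO2Et, NaH, THF, 0 °C → rt
Reagents that add atoms: triethyl phosphonoacetate, CCOC(=O)CP(=O)(OCC)OCC
Why: Horner–Wadsworth–Emmons olefination of an aryl aldehyde with a stabilised phosphonate should give the (E)-cinnamate, the geometry that step 6 turns into an equatorial C2 substituent.

**Step 2**
Reactants: 2 ethyl (E)-3-[5-(benzyloxy)-2-bromo-4-methoxyphenyl]prop-2-enoate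
Product: 3 (E)-3-[5-(benzyloxy)-2-bromo-4-methoxyphenyl]prop-2-en-1-ol
Conditions: DIBAL-H (2.2 equiv), CH2Cl2, −78 °C; Rochelle salt work-up
Reagents that add atoms: none
Why: DIBAL-H 1,2-reduction of the conjugated ester should stop at the allylic alcohol and leave the aryl bromide, alkene and benzyl ether untouched.

**Step 3**
Reactants: 3 (E)-3-[5-(benzyloxy)-2-bromo-4-methoxyphenyl]prop-2-en-1-ol
Product: 4 {[(E)-3-[5-(benzyloxy)-2-bromo-4-methoxyphenyl]prop-2-en-1-yl]oxy}tri(propan-2-yl)silane
Conditions: TIPSCl, imidazole, DMF, rt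
Reagents that add atoms: chlorotri(propan-2-yl)silane, CC(C)[Si](Cl)(C(C)C)C(C)C
Why: Silylation of a primary allylic alcohol; the bulky, weakly Lewis-basic TIPS ether is chosen so that the cinnamyl C–O bond does not ionise in step 6.

**Step 4**
Reactants: 4 {[(E)-3-[5-(benzyloxy)-2-bromo-4-methoxyphenyl]prop-2-en-1-yl]oxy}tri(propan-2-yl)silane; 5 (R)-epichlorohydrin
Product: 8 (2R)-2-({4-(benzyloxy)-5-methoxy-2-[(E)-3-(triisopropylsilyloxy)prop-1-en-1-yl]phenyl}methyl)oxirane, via arylmagnesium bromide 6 (not isolated), via chlorohydrin 7 (not isolated)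
Conditions: Mg, LiCl, THF, rt; CuI (10 mol %), 5, −30 → 0 °C; then KOt-Bu, 0 °C → rt
Reagents that add atoms: none
Why: Grignard formation, copper-catalysed opening of the oxirane of epichlorohydrin at its CH2 terminus and base-induced closure of the chlorohydrin alkoxide is the standard route to enantiopure 2-benzyloxiranes; no bond to the stereocentre is broken, so (R)-5 should give (R)-8.

**Step 5**
Reactants: 9 1-(benzyloxy)-4-bromo-2-methoxybenzene
Product: 11 [4-(benzyloxy)-3-methoxyphenyl]trimethylsilane, via aryllithium 10 (not isolated)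
Conditions: n-BuLi, THF, −78 °C; then Me3SiCl, −78 °C → rt
Reagents that add atoms: chlorotrimethylsilane, C[Si](C)(C)Cl
Why: Bromine–lithium exchange and C-silylation; the silicon marks the carbon para to OBn as the site of electrophilic ipso-substitution in step 6.

**Step 6**
Reactants: 8 (2R)-2-({4-(benzyloxy)-5-methoxy-2-[(E)-3-(triisopropylsilyloxy)prop-1-en-1-yl]phenyl}methyl)oxirane; 11 [4-(benzyloxy)-3-methoxyphenyl]trimethylsilane
Product: 14 (1S,2R,3R)-7-(benzyloxy)-1-[4-(benzyloxy)-3-methoxyphenyl]-3-(hydroxymethyl)-6-methoxy-2-[(triisopropylsilyloxy)methyl]-1,2,3,4-tetrahydronaphthalene, via benzylic cation 12 (not isolated), via trimethylsilyl ether 13 (not isolated)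
Conditions: 11 (2.5 equiv), TMSOTf (20 mol %), 2,6-di-tert-butyl-4-methylpyridine (20 mol %), CH2Cl2 (0.02 M), −78 → −40 °C; then K2CO3, MeOH, 0 °C
Reagents that add atoms: none
Why: Proposed new method: catalytic Me3Si+ (TMSOTf) activates the oxirane of 8, the electron-rich styrene attacks C3 through C2 with inversion (ring closure 6-exo-tet with respect to the breaking C3–O bond, both alkene carbons ending in the ring), and the resulting cation 12 at C1, benzylic and para to the C6 OMe, is captured by 11 at its silicon-bearing carbon, the expelled Me3Si+ ending on the oxygen of the next oxirane so that no proton is released. The closest known reaction types are Lewis-acid 6-exo cyclisations of terminal epoxides onto arenes and alkenes, the intramolecular Prins/intermolecular Friedel–Crafts cascade that converts 2-(2-vinylphenyl)acetaldehydes and arenes into 4-aryltetralin-2-ols, ipso-substitution of aryltrimethylsilanes by carbon electrophiles, and trans-selective Friedel–Crafts arylation of benzylic cations bearing a neighbouring stereocentre. The only ring closed is the carbocycle C1–C2–C3–C4–C4a–C8a (through the C2–C3 bond), while the oxirane opens. C3 comes from (R)-epichlorohydrin and is inverted stereospecifically by backside attack (the descriptor stays R because the priorities change); C2 is set by a chair-like transition state in which the E-alkene keeps CH2OTIPS, and the oxirane its CH2O arm, equatorial (2,3-trans); C1 is set last, the arene adding anti to the neighbouring C2 substituent (1,2-trans), which is also the all-equatorial arrangement favoured if the arylation is reversible. The step needs attack of the alkene through C2 and not C1 (secured by the p-methoxybenzylic cation that only this mode gives), attack at the internal oxirane carbon (six- rather than seven-membered ring), capture of 12 by the external arene before elimination (excess 11, low temperature, a hindered pyridine that only scavenges triflic acid) and bond formation para to OBn rather than para to OMe (secured by ipso-substitution at silicon).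

**Step 7**
Reactants: 14 (1S,2R,3R)-7-(benzyloxy)-1-[4-(benzyloxy)-3-methoxyphenyl]-3-(hydroxymethyl)-6-methoxy-2-[(triisopropylsilyloxy)methyl]-1,2,3,4-tetrahydronaphthalene
Product: 15 (1S,2R,3R)-7-(benzyloxy)-3-[(benzyloxy)methyl]-1-[4-(benzyloxy)-3-methoxyphenyl]-6-methoxy-2-[(triisopropylsilyloxy)methyl]-1,2,3,4-tetrahydronaphthalene
Conditions: NaH, BnBr, Bu4NI (cat.), THF–DMF, 0 °C → rt
Reagents that add atoms: benzyl bromide, BrCc1ccccc1
Why: Williamson etherification of the only free hydroxyl protects the C3 CH2OH as a benzyl ether that will leave together with the two phenolic benzyl groups.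

**Step 8**
Reactants: 15 (1S,2R,3R)-7-(benzyloxy)-3-[(benzyloxy)methyl]-1-[4-(benzyloxy)-3-methoxyphenyl]-6-methoxy-2-[(triisopropylsilyloxy)methyl]-1,2,3,4-tetrahydronaphthalene
Product: 16 [(1S,2R,3R)-7-(benzyloxy)-3-[(benzyloxy)methyl]-1-[4-(benzyloxy)-3-methoxyphenyl]-6-methoxy-1,2,3,4-tetrahydronaphthalen-2-yl]methanol
Conditions: Bu4NF, THF, rt
Reagents that add atoms: none
Why: Fluoride-induced desilylation should cleave the TIPS ether selectively and free the C2 CH2OH alone; benzyl ethers are inert.

**Step 9**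
Reactants: 16 [(1S,2R,3R)-7-(benzyloxy)-3-[(benzyloxy)methyl]-1-[4-(benzyloxy)-3-methoxyphenyl]-6-methoxy-1,2,3,4-tetrahydronaphthalen-2-yl]methanol
Product: 17 [(1S,2R,3R)-7-(benzyloxy)-3-[(benzyloxy)methyl]-1-[4-(benzyloxy)-3-methoxyphenyl]-6-methoxy-1,2,3,4-tetrahydronaphthalen-2-yl]methyl hydrogen sulfate
Conditions: SO3·pyridine (4 equiv), pyridine, 40 °C
Reagents that add atoms: sulfur trioxide–pyridine complex, [O-]S(=O)(=O)[n+]1ccccc1
Why: O-Sulfation of the single free primary alcohol with the SO3–pyridine complex; no other nucleophilic group is present.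

**Step 10**
Reactants: 17 [(1S,2R,3R)-7-(benzyloxy)-3-[(benzyloxy)methyl]-1-[4-(benzyloxy)-3-methoxyphenyl]-6-methoxy-1,2,3,4-tetrahydronaphthalen-2-yl]methyl hydrogen sulfate
Product: 18 [(1S,2R,3R)-7-hydroxy-1-(4-hydroxy-3-methoxyphenyl)-3-(hydroxymethyl)-6-methoxy-1,2,3,4-tetrahydronaphthalen-2-yl]methyl hydrogen sulfate (target)
Conditions: H2 (1 atm), 10% Pd/C, MeOH, rt
Reagents that add atoms: none
Why: Catalytic hydrogenolysis should remove the three O-benzyl groups (two aryl ethers, one alkyl ether) under neutral conditions that an alkyl sulfate salt tolerates; no stereocentre is at risk.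

**Compound list**
1 | 5-(benzyloxy)-2-bromo-4-methoxybenzaldehyde | O=Cc1cc(OCc2ccccc2)c(OC)cc1Br | starting material
2 | ethyl (E)-3-[5-(benzyloxy)-2-bromo-4-methoxyphenyl]prop-2-enoate | CCOC(=O)/C=C/c1cc(OCc2ccccc2)c(OC)cc1Br | intermediate
3 | (E)-3-[5-(benzyloxy)-2-bromo-4-methoxyphenyl]prop-2-en-1-ol | OC/C=C/c1cc(OCc2ccccc2)c(OC)cc1Br | intermediate
4 | {[(E)-3-[5-(benzyloxy)-2-bromo-4-methoxyphenyl]prop-2-en-1-yl]oxy}tri(propan-2-yl)silane | CC(C)[Si](OC/C=C/c1cc(OCc2ccccc2)c(OC)cc1Br)(C(C)C)C(C)C | intermediate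
5 | (R)-epichlorohydrin, (2R)-2-(chloromethyl)oxirane | ClC[C@H]1CO1 | starting material
6 | {4-(benzyloxy)-5-methoxy-2-[(E)-3-(triisopropylsilyloxy)prop-1-en-1-yl]phenyl}magnesium bromide | CC(C)[Si](OC/C=C/c1cc(OCc2ccccc2)c(OC)cc1[Mg]Br)(C(C)C)C(C)C | intermediate
7 | (2R)-1-chloro-3-{4-(benzyloxy)-5-methoxy-2-[(E)-3-(triisopropylsilyloxy)prop-1-en-1-yl]phenyl}propan-2-ol (present as its magnesium alkoxide) | CC(C)[Si](OC/C=C/c1cc(OCc2ccccc2)c(OC)cc1C[C@@H](O)CCl)(C(C)C)C(C)C | intermediate
8 | (2R)-2-({4-(benzyloxy)-5-methoxy-2-[(E)-3-(triisopropylsilyloxy)prop-1-en-1-yl]phenyl}methyl)oxirane | CC(C)[Si](OC/C=C/c1cc(OCc2ccccc2)c(OC)cc1C[C@@H]3CO3)(C(C)C)C(C)C | intermediate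
9 | 1-(benzyloxy)-4-bromo-2-methoxybenzene | COc1cc(Br)ccc1OCc1ccccc1 | starting material
10 | [4-(benzyloxy)-3-methoxyphenyl]lithium | [Li]c1ccc(OCc2ccccc2)c(OC)c1 | intermediate
11 | [4-(benzyloxy)-3-methoxyphenyl]trimethylsilane | COc1cc([Si](C)(C)C)ccc1OCc1ccccc1 | intermediate
12 | (2R,3R)-7-(benzyloxy)-6-methoxy-2-[(triisopropylsilyloxy)methyl]-3-[(trimethylsilyloxy)methyl]-1,2,3,4-tetrahydronaphthalen-1-ylium triflate (C1 cation; C2 and C3 substituents trans) | C[Si](C)(C)OC[C@@H]1Cc2cc(OC)c(OCc3ccccc3)cc2[CH+][C@H]1CO[Si](C(C)C)(C(C)C)C(C)C.[O-]S(=O)(=O)C(F)(F)F | intermediate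
13 | (1S,2R,3R)-7-(benzyloxy)-1-[4-(benzyloxy)-3-methoxyphenyl]-6-methoxy-2-[(triisopropylsilyloxy)methyl]-3-[(trimethylsilyloxy)methyl]-1,2,3,4-tetrahydronaphthalene | COc1cc([C@H]2c3cc(OCc4ccccc4)c(OC)cc3C[C@@H](CO[Si](C)(C)C)[C@@H]2CO[Si](C(C)C)(C(C)C)C(C)C)ccc1OCc5ccccc5 | intermediate
14 | (1S,2R,3R)-7-(benzyloxy)-1-[4-(benzyloxy)-3-methoxyphenyl]-3-(hydroxymethyl)-6-methoxy-2-[(triisopropylsilyloxy)methyl]-1,2,3,4-tetrahydronaphthalene (all-trans) | COc1cc([C@H]2c3cc(OCc4ccccc4)c(OC)cc3C[C@@H](CO)[C@@H]2CO[Si](C(C)C)(C(C)C)C(C)C)ccc1OCc5ccccc5 | intermediate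
15 | (1S,2R,3R)-7-(benzyloxy)-3-[(benzyloxy)methyl]-1-[4-(benzyloxy)-3-methoxyphenyl]-6-methoxy-2-[(triisopropylsilyloxy)methyl]-1,2,3,4-tetrahydronaphthalene | COc1cc([C@H]2c3cc(OCc4ccccc4)c(OC)cc3C[C@@H](COCc6ccccc6)[C@@H]2CO[Si](C(C)C)(C(C)C)C(C)C)ccc1OCc5ccccc5 | intermediate
16 | [(1S,2R,3R)-7-(benzyloxy)-3-[(benzyloxy)methyl]-1-[4-(benzyloxy)-3-methoxyphenyl]-6-methoxy-1,2,3,4-tetrahydronaphthalen-2-yl]methanol | COc1cc([C@H]2c3cc(OCc4ccccc4)c(OC)cc3C[C@@H](COCc6ccccc6)[C@@H]2CO)ccc1OCc5ccccc5 | intermediate
17 | [(1S,2R,3R)-7-(benzyloxy)-3-[(benzyloxy)methyl]-1-[4-(benzyloxy)-3-methoxyphenyl]-6-methoxy-1,2,3,4-tetrahydronaphthalen-2-yl]methyl hydrogen sulfate | COc1cc([C@H]2c3cc(OCc4ccccc4)c(OC)cc3C[C@@H](COCc6ccccc6)[C@@H]2COS(=O)(=O)O)ccc1OCc5ccccc5 | intermediate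
18 | [(1S,2R,3R)-7-hydroxy-1-(4-hydroxy-3-methoxyphenyl)-3-(hydroxymethyl)-6-methoxy-1,2,3,4-tetrahydronaphthalen-2-yl]methyl hydrogen sulfate | COc1cc([C@H]2c3cc(O)c(OC)cc3C[C@@H](CO)[C@@H]2COS(=O)(=O)O)ccc1O | target

**Step count and risks**
Total steps: 10. Longest linear sequence: 9 steps (1–4, then 6–10); step 5 is the one-step side branch.

Step 6 (Proposed new method; highest risk). The activated oxirane may rearrange by hydride or aryl shift, or close through a boat-like transition state, before or instead of the planned closure. The C1 cation may be lost by elimination or oligomerisation before it is captured. Capture may occur at the arene carbon para to OMe. The fallback separates the two bond formations into operations of known type, sets out from 8 and returns at 15; it answers the capture and regiochemistry problems, not oxirane rearrangement. First, 8 would be cyclised on its own (TMSOTf 10 mol %, 2,6-di-tert-butyl-4-methylpyridine, CH2Cl2, −78 °C), a Lewis-acid epoxide–olefin cyclisation in which the cation is captured by the oxygen released from the oxirane. This should give the bridged benzylic ether with a C1–O–CH2–C3 bridge (C1–O and C3–CH2 cis, C2 CH2OTIPS trans to both) F1. Second, F1 would serve as the benzylic electrophile in a conventional Lewis-acid Friedel–Crafts alkylation of free guaiacol (2-methoxyphenol, 5 equiv, FeCl3 10 mol %, CH2Cl2, 0 °C). Alkylation para to the phenolic OH and anti to the C2 substituent should give the (1S,2R,3R)-1-(4-hydroxy-3-methoxyphenyl) analogue of 14 F2. Third, NaH and BnBr (2.5 equiv each, as in step 7) would benzylate the phenol and the C3 CH2OH together to give 15.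

Step 7. Under alkoxide conditions the TIPS group may migrate from the C2 CH2O oxygen to the neighbouring C3 CH2O−, scrambling which oxygen is benzylated. The fallback avoids any alkoxide, sets out from 13 and returns at 15. The cascade of step 6 would be worked up without methanolysis so that trimethylsilyl ether 13 is isolated. Reductive etherification of 13 (PhCHO, Et3SiH, TMSOTf 10 mol %, CH2Cl2, −78 °C) would then convert the C3 CH2OSiMe3 directly into the benzyl ether 15. No new compound is made (F0).

Step 10. The sulfate monoester may be partly lost by solvolysis on the catalyst, or the alkyl benzyl ether next to it may be cleaved incompletely. The fallback carries the sulfate in masked form, sets out from 16 and returns at 18. Alcohol 16 would be treated with 2,2,2-trichloroethyl chlorosulfate (Et3N, DMAP, THF) to give the neutral 2,2,2-trichloroethyl sulfate diester of 16 F3. One transfer hydrogenolysis (Pd/C, HCO2NH4, MeOH) would then remove the three benzyl groups and the trichloroethyl group and give 18 as its ammonium salt.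

**Further compounds**
F1 | step 6 | bridged ether: tetralin core of 14 without the C1 aryl group, C1 joined through O–CH2 to C3 (C1–O and C3–CH2 cis), C2 CH2OTIPS trans to both, C6 OMe, C7 OBn | CC(C)[Si](OC[C@@H]1[C@H]2OC[C@@H]1Cc3cc(OC)c(OCc4ccccc4)cc32)(C(C)C)C(C)C
F2 | step 6 | (1S,2R,3R)-7-(benzyloxy)-1-(4-hydroxy-3-methoxyphenyl)-3-(hydroxymethyl)-6-methoxy-2-[(triisopropylsilyloxy)methyl]-1,2,3,4-tetrahydronaphthalene | COc1cc([C@H]2c3cc(OCc4ccccc4)c(OC)cc3C[C@@H](CO)[C@@H]2CO[Si](C(C)C)(C(C)C)C(C)C)ccc1O
F0 | step 7 | none | none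
F3 | step 10 | [(1S,2R,3R)-7-(benzyloxy)-3-[(benzyloxy)methyl]-1-[4-(benzyloxy)-3-methoxyphenyl]-6-methoxy-1,2,3,4-tetrahydronaphthalen-2-yl]methyl 2,2,2-trichloroethyl sulfate | COc1cc([C@H]2c3cc(OCc4ccccc4)c(OC)cc3C[C@@H](COCc6ccccc6)[C@@H]2COS(=O)(=O)OCC(Cl)(Cl)Cl)ccc1OCc5ccccc5
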